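# Proposed total synthesis of CNP0204264.1 via desymmetrising aldol-lactonisation of a prochiral glutaric anhydride

## Analysis of the target

The target 28 is a daucane sesquiterpenoid: a trans-fused bicyclo[5.3.0]decane in which a cyclopentane (C1–C5) shares the C1–C5 bond with a cycloheptane (C5–C10, C1) that carries an exocyclic methylene at C8. There are six stereocentres: the quaternary C1 (methyl), the fully substituted carbinol C4 (isopropyl, OH), the ring-fusion CH C5, the acyloxy carbon C6 and the cis-diol carbons C9 and C10. On the five-membered ring the C4 oxygen, C6 and the C1 methyl share one face, while the isopropyl group, H5 and C10 share the other. On the seven-membered ring H5, O6, O9 and O10 all lie on the face opposite the C1 methyl (called α below). The sensitive groups are the tertiary C4 alcohol (dehydration), the allylic C9 alcohol next to a 1,1-disubstituted alkene (ionisation, alkene migration) and a single isovalerate among three free hydroxyls (acyl migration or cleavage under base). The difficulty lies in three contiguous stereocentres C4/C5/C1, two of them without hydrogen, in the trans ring fusion, in closing a seven-membered ring, and in telling four oxygens apart. The plan rests on two features. First, C1 carries two two-carbon arms that both end in oxygenated carbon (C5–C6 and C10–C9), so C1 is the prochiral central carbon of a 3,3-disubstituted glutaric acid. Second, O4 is cis to C6 across the C4–C5 bond, so O4–C4–C5–C6 can be written as a β-lactone fused to the cyclopentane.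

## Retrosynthetic reasoning

**C9 and C10 oxygens (28 ⇐ 27 ⇐ 26 ⇐ 24).** The last bonds cut are the two O–Si bonds of 27, then the C9–H bond (back to ketone 26) and the C10–O bond (back to enone 24). C10 is a methylene between the quaternary C1 and C9, so its only handle is a C9 carbonyl. Enolisation of 24 can go only towards C10, because C8 bears no hydrogen. The forward steps must deliver oxygen to C10 from the α-face, which the pseudoaxial C1 methyl leaves open, and hydride to C9 so that the new hydroxyl is cis to O10.

**Seven-membered ring (24 ⇐ 23 ⇐ 22).** The ring is opened at C8–C9. A vinyl halide/aldehyde coupling across this bond gives the exocyclic methylene and the C9 oxygen in one step. Cutting C6–C7 or C7–C8 would leave the 1,1-disubstituted alkene to be built separately. The C9 configuration of 23 does not matter because C9 is oxidised to the ketone of 24.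

**Ester and C6–C7 bond (22 ⇐ 21 ⇐ 20 ⇐ 18 + 19; 18 ⇐ 16 + 17).** The isovalerate is traced back to 19 and put on at the stage of 18, where the only acylable hydroxyl is at C6 (the other is tertiary). This removes any later protecting-group exchange among the C6, C9 and C10 oxygens. The C6–C7 bond is cut to aldehyde 16 and the three-carbon bromoallyl donor 17. In 16 the free C4 hydroxyl sits cis to the formyl group and can steer the incoming carbon to the face that gives 6S.

**Differentiation of the two arms (16 ⇐ 15 ⇐ 14 ⇐ 13 ⇐ 12).** The C6 aldehyde and the protected C9 alcohol are traced to the two carbonyls of 12. These differ in kind: a free acid on the C10–C9 arm and a lactone on C5–C6. An electrophilic hydride reduces the acid only, a nucleophilic hydride then opens the lactone, so the arms never need a selective protection.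

**Key disconnection (12 ⇐ 11).** In 12 the C4–C5 bond and the O4–C6 acyl bond are cut and the C6 carbonyl is joined to the carboxyl of the other arm. This gives the achiral anhydride 11, in which a mirror plane passes through C1, its methyl group and the keto side chain. The forward step must choose one of the two enantiotopic CH2C(=O) arms, form C4–C5 on one enolate face and close the β-lactone. It sets C1, C5 and C4 together, and C4 already carries its isopropyl group.

**Anhydride (11 ⇐ 10 ⇐ 9).** The anhydride comes from diacid 10. Its two acetic acid arms are the two halves of the ring alkene of cyclopentene 9, so one oxidative cleavage delivers both with the correct carbon count.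

**Side chain and quaternary carbon (9 ⇐ 8 ⇐ 5 + 6; 5 ⇐ 4 ⇐ 3 ⇐ 1 + 2).** The C2–C3 bond is cut next to the ketone: a crossed aldol condensation of the non-enolisable aldehyde 5 with ketone 6, then conjugate reduction. Aldehyde 5 comes from ester 1 by α-methylation with 2 and adjustment of the oxidation state.

## Alternatives that were turned down

**Alternative 1:** Cope rearrangement of a cis-dialkenyl bicyclo[3.1.0]hexane.
- Disconnection: the C7–C8 bond is cut and a temporary C5–C10 cyclopropane bond is added.
- Key step: on warming, the cis-divinylcyclopropane undergoes a boat [3,3] shift that forms C7–C8, breaks C5–C10 and gives the hydroazulene diene A1 (C5=C6, C9=C10, C8 silyl ether, C4 ketal).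
- For: the whole bicyclic skeleton forms in one reagent-free, stereospecific step driven by strain release. The C9=C10 alkene sits where a syn-dihydroxylation from the open α-face would give the cis-diol directly. On that point it is stronger than the chosen route, which must set C9 by a ketone reduction.
- Against: A1 holds only the C1 stereocentre of the target (its C8 centre is later destroyed). Two ring alkenes must be told apart. The isopropyl group has to be added late to a hindered, enolisable C4 cyclopentanone. C8 must be oxidised and methylenated at the end. The enantioenriched cyclopropane needs its own asymmetric step.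
- Comparison: the chosen route gives in its key step the finished C4 carbinol with C5 and C1, and two arms already at different oxidation levels. The redox tail after A1 would be at least as long.

**Alternative 2:** Rhodium carbenoid C–H insertion.
- Disconnection: the C1–C5 bond.
- Key step: an α-diazo β-keto ester gives, with a dirhodium carboxylate, a carbenoid at C5 that inserts into the tertiary C1–H bond with retention and closes the cyclopentanone A2.
- For: 1,5-insertion into a tertiary C–H bond is well established and the quaternary centre is copied from a chiral-pool stereocentre without loss. On reliability of the key step it is clearly stronger than the chosen route.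
- Against: A2 carries one of the six stereocentres. C5 is epimerisable. C4 is a β-keto ester carbonyl to which an isopropyl nucleophile cannot be added without masking and without a facial problem. The C4/C5/C6 relationship and the whole seven-membered ring are still to be made. The diazo precursor needs several degradative steps from the terpene.
- Comparison: the chosen route accepts a riskier key step and in return leaves no open stereochemical problem on the five-membered ring.

**Alternative 3:** Silicon-tethered radical cyclisation with allyl transfer.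
- Disconnection: the C5–C6 and C1–C10 bonds.
- Key step: the radical from a bromomethylsilyl ether of the C4 carbinol closes 5-exo onto C5, and the tertiary C1 radical is trapped by a tin allyl donor to give oxasilolane A3.
- For: both reaction types are known. The cis-fused oxasilolane forces C6 cis to O4 just as the β-lactone does. The allyl group should enter anti to the new ring, giving the correct C1. Oxidative removal of silicon would give the same diol pattern as 15. It is equal on stereocontrol and stronger on precedent.
- Against: intermolecular trapping of a hindered tertiary radical to build a quaternary centre is slow and competes with premature quenching. Tin is stoichiometric. The allyl group has one carbon too many and must be cut back to C9. The cyclopentenyl substrate must be derived from a six-membered terpene alcohol, whose optical purity then limits that of the product.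
- Comparison: the chosen route offers catalytic control of absolute configuration from achiral materials and two arms of the right length and oxidation state straight from the key step.

Key step: step 8

## Assumptions and conventions

- The (R)-enantiomer of homobenzotetramisole is assumed to give the (1R,2R,5R) lactone 12. If the sense of induction is opposite, the (S)-catalyst is used and nothing else changes.
- Daucane locants (C1 quaternary methyl carbon, C4 isopropyl carbinol, C5 ring-fusion CH, C6 ester carbon, C8 methylene-bearing carbon, C9/C10 diol carbons) are used for the atoms of all intermediates. α is the face of the bicycle opposite the C1 methyl group.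

## Route

Step 1
Reactants: 1 methyl cyclopent-3-ene-1-carboxylate; 2 iodomethane
Product: 3 methyl 1-methylcyclopent-3-ene-1-carboxylate
Conditions: LiN(iPr)2, THF, −78 °C; then 2, −78 °C → rt
Reagents that add atoms: iodomethane 2, CI
Why: Ester enolate alkylation; deprotonation at the only α-carbon and SN2 methylation create the quaternary carbon that becomes C1, still achiral.

Step 2
Reactants: 3 methyl 1-methylcyclopent-3-ene-1-carboxylate
Product: 4 (1-methylcyclopent-3-en-1-yl)methanol
Conditions: LiAlH4, Et2O, 0 °C
Reagents that add atoms: none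
Why: Hydride reduction of the ester to the primary alcohol; the isolated ring alkene is inert to LiAlH4.

Step 3
Reactants: 4 (1-methylcyclopent-3-en-1-yl)methanol
Product: 5 1-methylcyclopent-3-ene-1-carbaldehyde
Conditions: (COCl)2, DMSO, CH2Cl2, −78 °C; Et3N, −78 → 0 °C; used as a concentrated solution
Reagents that add atoms: none
Why: Swern oxidation stops at the aldehyde; 5 has no α-hydrogen, so it cannot self-condense, and it is carried on in solution because it is volatile.

Step 4
Reactants: 5 1-methylcyclopent-3-ene-1-carbaldehyde; 6 3-methylbutan-2-one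
Product: 8 (E)-4-methyl-1-(1-methylcyclopent-3-en-1-yl)pent-1-en-3-one, via aldol adduct 7 (not isolated)
Conditions: 6 (5 equiv), NaOH (aq), EtOH, 50 °C
Reagents that add atoms: 3-methylbutan-2-one 6, CC(C)C(C)=O
Why: Claisen–Schmidt (crossed aldol) condensation; 5 cannot enolise, the aldol addition is reversible and only the adduct 7 formed at the methyl group of 6 can dehydrate, so the E-enone is the thermodynamic sink.

Step 5
Reactants: 8 (E)-4-methyl-1-(1-methylcyclopent-3-en-1-yl)pent-1-en-3-one
Product: 9 4-methyl-1-(1-methylcyclopent-3-en-1-yl)pentan-3-one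
Conditions: [(Ph3P)CuH]6 (0.25 equiv), H2O (5 equiv), THF, rt
Reagents that add atoms: none
Why: Copper hydride conjugate reduction; the phosphine-stabilised hydride of monovalent copper adds only to the polarised enone C=C and spares the isolated cyclopentene, which is the latent pair of acetic acid arms.

Step 6
Reactants: 9 4-methyl-1-(1-methylcyclopent-3-en-1-yl)pentan-3-one
Product: 10 3-methyl-3-(4-methyl-3-oxopentyl)pentanedioic acid
Conditions: RuCl3·xH2O (3 mol%), NaIO4 (4.5 equiv), MeCN/EtOAc/H2O, rt
Reagents that add atoms: sodium periodate, [Na+].[O-]I(=O)(=O)=O; water, O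
Why: RuO4-catalysed oxidative cleavage of the cis-disubstituted ring alkene gives both CH2CO2H arms in one operation; the saturated ketone is not attacked.

Step 7
Reactants: 10 3-methyl-3-(4-methyl-3-oxopentyl)pentanedioic acid
Product: 11 4-methyl-4-(4-methyl-3-oxopentyl)oxane-2,6-dione
Conditions: Ac2O, 100 °C; evaporation, bulb-to-bulb distillation
Reagents that add atoms: none
Why: Cyclodehydration of a 3,3-disubstituted glutaric acid, made fast by the gem-disubstitution (Thorpe–Ingold effect); 11 is achiral with a mirror plane through C1.

Step 8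
Reactants: 11 4-methyl-4-(4-methyl-3-oxopentyl)oxane-2,6-dione
Product: 12 2-[(1R,2R,5R)-2-methyl-7-oxo-5-(propan-2-yl)-6-oxabicyclo[3.2.0]heptan-2-yl]acetic acid
Conditions: (R)-HBTM (homobenzotetramisole, 20 mol%), iPr2NEt (1.5 equiv), LiCl (1.0 equiv), CH2Cl2, 0 °C → rt, slow addition of 11; 1 M HCl work-up
Reagents that add atoms: none
Why: Proposed new method: the isothiourea should attack one carbonyl of 11 reversibly to give an N-acyl isothiouronium ion that carries its own carboxylate, which (with iPr2NEt as proton shuttle) removes an α-proton and generates the ammonium enolate at C5; this enolate adds to the tethered isopropyl ketone in a 5-(enolexo)-exo-trig aldol that forms C4–C5 and closes the cyclopentane, and the C4 alkoxide then expels the catalyst in a 4-exo-trig acyl transfer that closes the β-lactone. The closest known reaction type is the nucleophile-catalysed aldol-lactonisation of 6-oxo carboxylic acids activated in situ, which gives the same cyclopentane-fused β-lactones, together with the catalytic enantioselective ring opening of prochiral glutaric anhydrides; here the anhydride itself is the activated acyl donor, so no coupling agent is needed. Because ring opening is reversible, the two enantiotopic arms interconvert through 11 and the product-determining event is the aldol-lactonisation, in which C1, C5 and C4 are fixed together. C5 is controlled by the catalyst, whose phenyl-bearing stereocentre shields one face of the planar acyl ammonium enolate; C4 follows from C5 because the four-membered ring can only be cis-fused, which puts O4 and C6 on one face. C1 is set by which arm reacts on that enolate face: the transition state with the small methyl group next to the bulky acyl isothiouronium unit and the solvated carboxylate arm on the open convex side should be preferred, giving methyl cis to C6. The step needs enantiotopic arm selection, enolate-face selection and C–C bond formation in preference to simple return to 11; the first two are expected from the catalyst and the concave/convex bias of the forming bicyclo[3.2.0] framework, the last from the proximity of the ketone enforced by the quaternary carbon and from LiCl activation of the ketone.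

Step 9
Reactants: 12 2-[(1R,2R,5R)-2-methyl-7-oxo-5-(propan-2-yl)-6-oxabicyclo[3.2.0]heptan-2-yl]acetic acid
Product: 13 (1R,2R,5R)-2-(2-hydroxyethyl)-2-methyl-5-(propan-2-yl)-6-oxabicyclo[3.2.0]heptan-7-one
Conditions: BH3·SMe2 (1.3 equiv), THF, 0 °C → rt; MeOH quench; used at once
Reagents that add atoms: none
Why: Borane reduces the free carboxylic acid through its acyloxyborane far faster than it attacks lactones, so the β-lactone is kept; 13 is not stored because its hydroxyl could slowly translactonise.

Step 10
Reactants: 13 (1R,2R,5R)-2-(2-hydroxyethyl)-2-methyl-5-(propan-2-yl)-6-oxabicyclo[3.2.0]heptan-7-one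
Product: 14 (1R,2R,5R)-2-[2-(tert-butyldimethylsilyloxy)ethyl]-2-methyl-5-(propan-2-yl)-6-oxabicyclo[3.2.0]heptan-7-one
Conditions: TBSOTf, 2,6-lutidine, CH2Cl2, −78 °C
Reagents that add atoms: tert-butyldimethylsilyl trifluoromethanesulfonate, CC(C)(C)[Si](C)(C)OS(=O)(=O)C(F)(F)F
Why: Silylation of the primary alcohol with a non-nucleophilic base at low temperature, conditions that do not open the β-lactone.

Step 11
Reactants: 14 (1R,2R,5R)-2-[2-(tert-butyldimethylsilyloxy)ethyl]-2-methyl-5-(propan-2-yl)-6-oxabicyclo[3.2.0]heptan-7-one
Product: 15 (1R,2S,3R)-3-[2-(tert-butyldimethylsilyloxy)ethyl]-2-(hydroxymethyl)-3-methyl-1-(propan-2-yl)cyclopentan-1-ol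
Conditions: LiAlH4, THF, 0 °C
Reagents that add atoms: none
Why: Hydride reduction of the β-lactone by acyl–oxygen cleavage gives the primary C6 alcohol and frees the tertiary C4 hydroxyl without touching its configuration; the silyl ether survives.

Step 12
Reactants: 15 (1R,2S,3R)-3-[2-(tert-butyldimethylsilyloxy)ethyl]-2-(hydroxymethyl)-3-methyl-1-(propan-2-yl)cyclopentan-1-ol
Product: 16 (1R,2R,5R)-2-[2-(tert-butyldimethylsilyloxy)ethyl]-5-hydroxy-2-methyl-5-(propan-2-yl)cyclopentane-1-carbaldehyde
Conditions: Dess–Martin periodinane, NaHCO3, CH2Cl2, 0 °C → rt; used crude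
Reagents that add atoms: none
Why: Dess–Martin oxidation can act only on the primary alcohol, the C4 hydroxyl being tertiary; buffered non-basic conditions avoid retro-aldol cleavage, and C5 should hold its configuration because the formyl group already lies trans to its two larger neighbours (isopropyl on C4, silyloxyethyl arm on C1).

Step 13
Reactants: 16 (1R,2R,5R)-2-[2-(tert-butyldimethylsilyloxy)ethyl]-5-hydroxy-2-methyl-5-(propan-2-yl)cyclopentane-1-carbaldehyde; 17 2,3-dibromoprop-1-ene
Product: 18 (1R,2S,3R)-2-[(1S)-3-bromo-1-hydroxybut-3-en-1-yl]-3-[2-(tert-butyldimethylsilyloxy)ethyl]-3-methyl-1-(propan-2-yl)cyclopentan-1-ol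
Conditions: 17 (3 equiv), indium powder (2 equiv), THF/H2O (1:1), rt
Reagents that add atoms: 2,3-dibromoprop-1-ene 17, C=C(Br)CBr
Why: Barbier-type indium-mediated 2-bromoallylation in aqueous medium, which tolerates the free hydroxyl; the C4 hydroxyl and the aldehyde oxygen bind the metal (Cram-chelate arrangement, carbonyl oxygen syn to O4), and the allyl group should enter from the exposed face next to H5, away from the quaternary C1, which gives 6S.

Step 14
Reactants: 18 (1R,2S,3R)-2-[(1S)-3-bromo-1-hydroxybut-3-en-1-yl]-3-[2-(tert-butyldimethylsilyloxy)ethyl]-3-methyl-1-(propan-2-yl)cyclopentan-1-ol; 19 3-methylbutanoic anhydride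
Product: 20 (1S)-3-bromo-1-[(1S,2R,5R)-2-[2-(tert-butyldimethylsilyloxy)ethyl]-5-hydroxy-2-methyl-5-(propan-2-yl)cyclopentyl]but-3-en-1-yl 3-methylbutanoate
Conditions: 19, DMAP, Et3N, CH2Cl2, rt
Reagents that add atoms: 3-methylbutanoic anhydride 19, CC(C)CC(=O)OC(=O)CC(C)C
Why: DMAP-catalysed acylation is selective for the secondary C6 hydroxyl, since the tertiary C4 hydroxyl does not react; the ester of the target is thereby installed early and no later exchange of protecting groups is needed.

Step 15
Reactants: 20 (1S)-3-bromo-1-[(1S,2R,5R)-2-[2-(tert-butyldimethylsilyloxy)ethyl]-5-hydroxy-2-methyl-5-(propan-2-yl)cyclopentyl]but-3-en-1-yl 3-methylbutanoate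
Product: 21 (1S)-3-bromo-1-[(1S,2R,5R)-5-hydroxy-2-(2-hydroxyethyl)-2-methyl-5-(propan-2-yl)cyclopentyl]but-3-en-1-yl 3-methylbutanoate
Conditions: HF·pyridine, pyridine, THF, 0 °C → rt
Reagents that add atoms: none
Why: Fluoride cleavage of the primary silyl ether under buffered conditions that leave the ester, the vinyl bromide and the tertiary alcohol untouched.

Step 16
Reactants: 21 (1S)-3-bromo-1-[(1S,2R,5R)-5-hydroxy-2-(2-hydroxyethyl)-2-methyl-5-(propan-2-yl)cyclopentyl]but-3-en-1-yl 3-methylbutanoate
Product: 22 (1S)-3-bromo-1-[(1S,2R,5R)-5-hydroxy-2-methyl-2-(2-oxoethyl)-5-(propan-2-yl)cyclopentyl]but-3-en-1-yl 3-methylbutanoate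
Conditions: Dess–Martin periodinane, NaHCO3, CH2Cl2, 0 °C
Reagents that add atoms: none
Why: Dess–Martin oxidation of the primary alcohol to the C9 aldehyde, which has no α-stereocentre; the tertiary hydroxyl cannot form a lactol with it because O4 and the C10 arm lie on opposite faces of the cyclopentane.

Step 17
Reactants: 22 (1S)-3-bromo-1-[(1S,2R,5R)-5-hydroxy-2-methyl-2-(2-oxoethyl)-5-(propan-2-yl)cyclopentyl]but-3-en-1-yl 3-methylbutanoate
Product: 23 (3R,3aS,4S,8aR)-3,7-dihydroxy-8a-methyl-6-methylidene-3-(propan-2-yl)decahydroazulen-4-yl 3-methylbutanoate (both C9 epimers; azulene C7 is daucane C9)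
Conditions: CrCl2 (6 equiv), NiCl2 (5 mol%), DMSO/THF, rt, 0.005 M
Reagents that add atoms: none
Why: Intramolecular Nozaki–Hiyama–Kishi reaction; zerovalent nickel inserts into the C8–Br bond, transmetalation gives a vinylchromium species that adds only to the aldehyde (7-exo closure of C8–C9) and tolerates the ester and the free hydroxyl. The C9 configuration is not controlled and need not be, because C9 is oxidised in the next step.

Step 18
Reactants: 23 (3R,3aS,4S,8aR)-3,7-dihydroxy-8a-methyl-6-methylidene-3-(propan-2-yl)decahydroazulen-4-yl 3-methylbutanoate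
Product: 24 (3R,3aS,4S,8aR)-3-hydroxy-8a-methyl-6-methylidene-7-oxo-3-(propan-2-yl)decahydroazulen-4-yl 3-methylbutanoate
Conditions: Dess–Martin periodinane, NaHCO3, CH2Cl2, 0 °C → rt
Reagents that add atoms: none
Why: Dess–Martin oxidation converts both allylic C9 epimers into one α-methylene ketone; neutral buffered conditions avoid conjugate addition to the exocyclic enone.

Step 19
Reactants: 24 (3R,3aS,4S,8aR)-3-hydroxy-8a-methyl-6-methylidene-7-oxo-3-(propan-2-yl)decahydroazulen-4-yl 3-methylbutanoate
Product: 26 (3R,3aS,4S,8S,8aS)-8a-methyl-6-methylidene-7-oxo-3-(propan-2-yl)-3,8-bis(triethylsilyloxy)decahydroazulen-4-yl 3-methylbutanoate, via bis-silyl dienol ether 25 (not isolated)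
Conditions: TESOTf (3 equiv), Et3N, CH2Cl2, 0 °C → rt; then mCPBA, NaHCO3, CH2Cl2, −20 °C
Reagents that add atoms: triethylsilyl trifluoromethanesulfonate, CC[Si](CC)(CC)OS(=O)(=O)C(F)(F)F; 3-chloroperoxybenzoic acid, OOC(=O)c1cccc(Cl)c1
Why: Rubottom oxidation; soft enolisation can go only towards C10 because C8 bears no hydrogen, and the triflate also silylates the C4 hydroxyl. The peracid should epoxidise the electron-rich enol ether C9=C10 from the α-face, opposite the pseudoaxial C1 methyl, and silyl migration then gives the 10α-silyloxy ketone (10S).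

Step 20
Reactants: 26 (3R,3aS,4S,8S,8aS)-8a-methyl-6-methylidene-7-oxo-3-(propan-2-yl)-3,8-bis(triethylsilyloxy)decahydroazulen-4-yl 3-methylbutanoate
Product: 27 (3R,3aS,4S,7R,8S,8aS)-7-hydroxy-8a-methyl-6-methylidene-3-(propan-2-yl)-3,8-bis(triethylsilyloxy)decahydroazulen-4-yl 3-methylbutanoate
Conditions: NaBH4, CeCl3·7H2O, MeOH, −78 °C
Reagents that add atoms: none
Why: Luche 1,2-reduction of the α-methylene ketone; hydride is expected to add anti to the adjacent bulky 10α-silyloxy group, through the boat-like ring conformer in which the C1 methyl is remote from C9, giving the 9α-alcohol (9R) cis to O10. The ester is inert to NaBH4 at this temperature.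

Step 21
Reactants: 27 (3R,3aS,4S,7R,8S,8aS)-7-hydroxy-8a-methyl-6-methylidene-3-(propan-2-yl)-3,8-bis(triethylsilyloxy)decahydroazulen-4-yl 3-methylbutanoate
Product: 28 (3R,3aS,4S,7R,8S,8aS)-3,7,8-trihydroxy-8a-methyl-6-methylidene-3-(propan-2-yl)decahydroazulen-4-yl 3-methylbutanoate
Conditions: HF·pyridine, pyridine, THF, 0 °C → rt
Reagents that add atoms: none
Why: Fluoride cleavage of both triethylsilyl ethers under buffered conditions that avoid acyl migration, ionisation of the allylic C9 alcohol and dehydration at C4; this gives the target.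

## Compound list

1 | methyl cyclopent-3-ene-1-carboxylate | COC(=O)C1CC=CC1 | starting material
2 | iodomethane | CI | starting material
3 | methyl 1-methylcyclopent-3-ene-1-carboxylate | COC(=O)C1(C)CC=CC1 | intermediate
4 | (1-methylcyclopent-3-en-1-yl)methanol | OCC1(C)CC=CC1 | intermediate
5 | 1-methylcyclopent-3-ene-1-carbaldehyde | O=CC1(C)CC=CC1 | intermediate
6 | 3-methylbutan-2-one | CC(C)C(C)=O | starting material
7 | 1-hydroxy-4-methyl-1-(1-methylcyclopent-3-en-1-yl)pentan-3-one (racemic aldol adduct, not isolated) | CC(C)C(=O)CC(O)C1(C)CC=CC1 | intermediate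
8 | (E)-4-methyl-1-(1-methylcyclopent-3-en-1-yl)pent-1-en-3-one | CC(C)C(=O)/C=C/C1(C)CC=CC1 | intermediate
9 | 4-methyl-1-(1-methylcyclopent-3-en-1-yl)pentan-3-one | CC(C)C(=O)CCC1(C)CC=CC1 | intermediate
10 | 3-methyl-3-(4-methyl-3-oxopentyl)pentanedioic acid | CC(C)C(=O)CCC(C)(CC(=O)O)CC(=O)O | intermediate
11 | 4-methyl-4-(4-methyl-3-oxopentyl)oxane-2,6-dione | O=C1CC(C)(CCC(=O)C(C)C)CC(=O)O1 | intermediate
12 | 2-[(1R,2R,5R)-2-methyl-7-oxo-5-(propan-2-yl)-6-oxabicyclo[3.2.0]heptan-2-yl]acetic acid | OC(=O)C[C@@]1(C)CC[C@]2(C(C)C)OC(=O)[C@H]12 | intermediate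
13 | (1R,2R,5R)-2-(2-hydroxyethyl)-2-methyl-5-(propan-2-yl)-6-oxabicyclo[3.2.0]heptan-7-one | OCC[C@@]1(C)CC[C@]2(C(C)C)OC(=O)[C@H]12 | intermediate
14 | (1R,2R,5R)-2-[2-(tert-butyldimethylsilyloxy)ethyl]-2-methyl-5-(propan-2-yl)-6-oxabicyclo[3.2.0]heptan-7-one | CC(C)(C)[Si](C)(C)OCC[C@@]1(C)CC[C@]2(C(C)C)OC(=O)[C@H]12 | intermediate
15 | (1R,2S,3R)-3-[2-(tert-butyldimethylsilyloxy)ethyl]-2-(hydroxymethyl)-3-methyl-1-(propan-2-yl)cyclopentan-1-ol | CC(C)(C)[Si](C)(C)OCC[C@@]1(C)CC[C@@](O)(C(C)C)[C@@H]1CO | intermediate
16 | (1R,2R,5R)-2-[2-(tert-butyldimethylsilyloxy)ethyl]-5-hydroxy-2-methyl-5-(propan-2-yl)cyclopentane-1-carbaldehyde | CC(C)(C)[Si](C)(C)OCC[C@@]1(C)CC[C@@](O)(C(C)C)[C@@H]1C=O | intermediate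
17 | 2,3-dibromoprop-1-ene | C=C(Br)CBr | starting material
18 | (1R,2S,3R)-2-[(1S)-3-bromo-1-hydroxybut-3-en-1-yl]-3-[2-(tert-butyldimethylsilyloxy)ethyl]-3-methyl-1-(propan-2-yl)cyclopentan-1-ol | CC(C)(C)[Si](C)(C)OCC[C@@]1(C)CC[C@@](O)(C(C)C)[C@@H]1[C@@H](O)CC(Br)=C | intermediate
19 | 3-methylbutanoic anhydride | CC(C)CC(=O)OC(=O)CC(C)C | starting material
20 | (1S)-3-bromo-1-[(1S,2R,5R)-2-[2-(tert-butyldimethylsilyloxy)ethyl]-5-hydroxy-2-methyl-5-(propan-2-yl)cyclopentyl]but-3-en-1-yl 3-methylbutanoate | CC(C)(C)[Si](C)(C)OCC[C@@]1(C)CC[C@@](O)(C(C)C)[C@@H]1[C@@H](OC(=O)CC(C)C)CC(Br)=C | intermediate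
21 | (1S)-3-bromo-1-[(1S,2R,5R)-5-hydroxy-2-(2-hydroxyethyl)-2-methyl-5-(propan-2-yl)cyclopentyl]but-3-en-1-yl 3-methylbutanoate | OCC[C@@]1(C)CC[C@@](O)(C(C)C)[C@@H]1[C@@H](OC(=O)CC(C)C)CC(Br)=C | intermediate
22 | (1S)-3-bromo-1-[(1S,2R,5R)-5-hydroxy-2-methyl-2-(2-oxoethyl)-5-(propan-2-yl)cyclopentyl]but-3-en-1-yl 3-methylbutanoate | O=CC[C@@]1(C)CC[C@@](O)(C(C)C)[C@@H]1[C@@H](OC(=O)CC(C)C)CC(Br)=C | intermediate
23 | (3R,3aS,4S,8aR)-3,7-dihydroxy-8a-methyl-6-methylidene-3-(propan-2-yl)decahydroazulen-4-yl 3-methylbutanoate (both C9 epimers) | C=C1C[C@H](OC(=O)CC(C)C)[C@@H]2[C@](C)(CC[C@@]2(O)C(C)C)CC1O | intermediate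
24 | (3R,3aS,4S,8aR)-3-hydroxy-8a-methyl-6-methylidene-7-oxo-3-(propan-2-yl)decahydroazulen-4-yl 3-methylbutanoate | C=C1C[C@H](OC(=O)CC(C)C)[C@@H]2[C@](C)(CC[C@@]2(O)C(C)C)CC1=O | intermediate
25 | bis(triethylsilyl) derivative of 24: C4 triethylsilyl ether and C9-triethylsilyloxy 8(14),9-diene (not isolated) | C=C1C[C@H](OC(=O)CC(C)C)[C@@H]2[C@](C)(CC[C@@]2(O[Si](CC)(CC)CC)C(C)C)C=C1O[Si](CC)(CC)CC | intermediate
26 | (3R,3aS,4S,8S,8aS)-8a-methyl-6-methylidene-7-oxo-3-(propan-2-yl)-3,8-bis(triethylsilyloxy)decahydroazulen-4-yl 3-methylbutanoate | C=C1C[C@H](OC(=O)CC(C)C)[C@@H]2[C@](C)(CC[C@@]2(O[Si](CC)(CC)CC)C(C)C)[C@H](O[Si](CC)(CC)CC)C1=O | intermediate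
27 | (3R,3aS,4S,7R,8S,8aS)-7-hydroxy-8a-methyl-6-methylidene-3-(propan-2-yl)-3,8-bis(triethylsilyloxy)decahydroazulen-4-yl 3-methylbutanoate | C=C1C[C@H](OC(=O)CC(C)C)[C@@H]2[C@](C)(CC[C@@]2(O[Si](CC)(CC)CC)C(C)C)[C@H](O[Si](CC)(CC)CC)[C@@H]1O | intermediate
28 | (3R,3aS,4S,7R,8S,8aS)-3,7,8-trihydroxy-8a-methyl-6-methylidene-3-(propan-2-yl)decahydroazulen-4-yl 3-methylbutanoate (CNP0204264.1) | C=C1C[C@H](OC(=O)CC(C)C)[C@@H]2[C@](C)(CC[C@@]2(O)C(C)C)[C@H](O)[C@@H]1O | target

## Step count and least certain steps

Total step count: 21. Longest linear sequence: 21 steps (1 → 28); 2, 6, 17 and 19 enter directly.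

**Step 8 (key step, proposed new method).**
- What may go wrong: the acyl isothiouronium carboxylate may return to 11 faster than it enolises, so that there is no turnover. Discrimination between the two enantiotopic arms may be poor; attraction between the carboxylate arm and the cationic acyl unit could pull that arm to the concave side and give the C1 epimer. Enolate-face control may be incomplete.
- Fallback (known chemistry), from 11 back to 12: 11 is opened with benzyl alcohol under a cinchona-alkaloid-derived catalyst (desymmetrising alcoholysis of a prochiral glutaric anhydride) to the hemiester (3S)-5-(benzyloxy)-3-methyl-3-(4-methyl-3-oxopentyl)-5-oxopentanoic acid F1. The free acid arm of F1 is activated with p-toluenesulfonyl chloride and iPr2NEt and cyclised by the established nucleophile-catalysed aldol-lactonisation of 6-oxo acids (isothiourea or 4-pyrrolidinopyridine, LiCl) to benzyl 2-[(1R,2R,5R)-2-methyl-7-oxo-5-(propan-2-yl)-6-oxabicyclo[3.2.0]heptan-2-yl]acetate F2. Hydrogenolysis over Pd/C, which β-lactones tolerate, returns to 12.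

**Step 13.**
- What may go wrong: loss of facial control if the hindered tertiary hydroxyl does not hold the metal, giving C6 epimers; slow addition to an aldehyde flanked by two fully substituted carbons.
- Fallback, from 16 back to 18, replacing substrate control by reagent control: the tertiary hydroxyl of 16 is capped with 1-(trimethylsilyl)imidazole to give the trimethylsilyl ether aldehyde F3. F3 is treated with the chiral B-(2-bromoallyl)-1,3-bis(p-tolylsulfonyl)-4,5-diphenyl-1,3,2-diazaborolidine (from the corresponding bromoborane and 2-bromoallyltributylstannane, controller enantiomer chosen for 6S) to give the trimethylsilyl ether F4 of 18. K2CO3 in MeOH removes the trimethylsilyl group and returns to 18.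

**Step 17.**
- What may go wrong: oligomerisation or simple reduction of the C–Br bond instead of ring closure, because the two arms are trans on the cyclopentane and the ring is seven-membered.
- Fallback, from 16 back to 23, closing the same bond by nickel-catalysed reductive cyclisation of an ynal: 16 is propargylated (propargyl bromide, indium powder, THF/H2O, same chelate control) to (1R,2S,3R)-3-[2-(tert-butyldimethylsilyloxy)ethyl]-2-[(1S)-1-hydroxybut-3-yn-1-yl]-3-methyl-1-(propan-2-yl)cyclopentan-1-ol F5. F5 is acylated with 19 to the isovalerate F6, desilylated with HF·pyridine to the primary alcohol F7 and oxidised with Dess–Martin periodinane to the ynal F8. Ni(cod)2/PBu3 with Et3SiH joins the internal alkyne carbon to the aldehyde and delivers hydrogen to the terminal carbon, giving the 9-O-triethylsilyl ether F9 of 23 with the exocyclic methylene in place. Desilylation with HF·pyridine returns to 23.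

**Step 19.**
- What may go wrong: conjugate addition of the amine to the silyl-activated enone during enol ether formation; competing epoxidation of the exocyclic alkene; attack of the peracid on both faces of C10.
- Fallback, from 24 back to 26: the potassium enolate of 24 (KN(SiMe3)2, 2.2 equiv, THF, −78 °C; the first equivalent is taken by the C4 hydroxyl) is hydroxylated with a camphor-derived N-sulfonyl oxaziridine whose enantiomer reinforces α-face attack, giving (3R,3aS,4S,8S,8aS)-3,8-dihydroxy-8a-methyl-6-methylidene-7-oxo-3-(propan-2-yl)decahydroazulen-4-yl 3-methylbutanoate F10. Bis-silylation of F10 with TESOTf and 2,6-lutidine returns to 26.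

**Step 20.**
- What may go wrong: poor facial selectivity at C9. Attack through the chair-like conformer, anti to the C1 methyl, would give the 9β-alcohol, trans to O10.
- Fallback, from 26 back to 27, by inversion: the reduction is run so that the 9β-alcohol F11 (the C9 epimer of 27) is collected. Mitsunobu esterification of F11 with chloroacetic acid (Ph3P, DIAD) inverts the allylic centre from the open α-face to give the 9α-chloroacetate F12. Brief K2CO3/MeOH treatment cleaves the activated chloroacetate in preference to the hindered isovalerate and returns to 27.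

## Further compounds

F1 | step 8 | (3S)-5-(benzyloxy)-3-methyl-3-(4-methyl-3-oxopentyl)-5-oxopentanoic acid | O=C(OCc1ccccc1)C[C@@](CC(=O)O)(C)CCC(=O)C(C)C
F2 | step 8 | benzyl 2-[(1R,2R,5R)-2-methyl-7-oxo-5-(propan-2-yl)-6-oxabicyclo[3.2.0]heptan-2-yl]acetate | O=C(OCc1ccccc1)C[C@@]1(C)CC[C@]2(C(C)C)OC(=O)[C@H]12
F3 | step 13 | (1R,2R,5R)-2-[2-(tert-butyldimethylsilyloxy)ethyl]-2-methyl-5-(propan-2-yl)-5-(trimethylsilyloxy)cyclopentane-1-carbaldehyde | CC(C)(C)[Si](C)(C)OCC[C@@]1(C)CC[C@@](O[Si](C)(C)C)(C(C)C)[C@@H]1C=O
F4 | step 13 | trimethylsilyl ether of 18 at the tertiary C4 oxygen | CC(C)(C)[Si](C)(C)OCC[C@@]1(C)CC[C@@](O[Si](C)(C)C)(C(C)C)[C@@H]1[C@@H](O)CC(Br)=C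
F5 | step 17 | (1R,2S,3R)-3-[2-(tert-butyldimethylsilyloxy)ethyl]-2-[(1S)-1-hydroxybut-3-yn-1-yl]-3-methyl-1-(propan-2-yl)cyclopentan-1-ol | CC(C)(C)[Si](C)(C)OCC[C@@]1(C)CC[C@@](O)(C(C)C)[C@@H]1[C@@H](O)CC#C
F6 | step 17 | (1S)-1-[(1S,2R,5R)-2-[2-(tert-butyldimethylsilyloxy)ethyl]-5-hydroxy-2-methyl-5-(propan-2-yl)cyclopentyl]but-3-yn-1-yl 3-methylbutanoate | CC(C)(C)[Si](C)(C)OCC[C@@]1(C)CC[C@@](O)(C(C)C)[C@@H]1[C@@H](OC(=O)CC(C)C)CC#C
F7 | step 17 | (1S)-1-[(1S,2R,5R)-5-hydroxy-2-(2-hydroxyethyl)-2-methyl-5-(propan-2-yl)cyclopentyl]but-3-yn-1-yl 3-methylbutanoate | OCC[C@@]1(C)CC[C@@](O)(C(C)C)[C@@H]1[C@@H](OC(=O)CC(C)C)CC#C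
F8 | step 17 | (1S)-1-[(1S,2R,5R)-5-hydroxy-2-methyl-2-(2-oxoethyl)-5-(propan-2-yl)cyclopentyl]but-3-yn-1-yl 3-methylbutanoate | O=CC[C@@]1(C)CC[C@@](O)(C(C)C)[C@@H]1[C@@H](OC(=O)CC(C)C)CC#C
F9 | step 17 | 9-O-triethylsilyl ether of 23 (both C9 epimers) | C=C1C[C@H](OC(=O)CC(C)C)[C@@H]2[C@](C)(CC[C@@]2(O)C(C)C)CC1O[Si](CC)(CC)CC
F10 | step 19 | (3R,3aS,4S,8S,8aS)-3,8-dihydroxy-8a-methyl-6-methylidene-7-oxo-3-(propan-2-yl)decahydroazulen-4-yl 3-methylbutanoate | C=C1C[C@H](OC(=O)CC(C)C)[C@@H]2[C@](C)(CC[C@@]2(O)C(C)C)[C@H](O)C1=O
F11 | step 20 | (3R,3aS,4S,7S,8S,8aS)-7-hydroxy-8a-methyl-6-methylidene-3-(propan-2-yl)-3,8-bis(triethylsilyloxy)decahydroazulen-4-yl 3-methylbutanoate (C9 epimer of 27) | C=C1C[C@H](OC(=O)CC(C)C)[C@@H]2[C@](C)(CC[C@@]2(O[Si](CC)(CC)CC)C(C)C)[C@H](O[Si](CC)(CC)CC)[C@H]1O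
F12 | step 20 | 9α-chloroacetate of 27 | C=C1C[C@H](OC(=O)CC(C)C)[C@@H]2[C@](C)(CC[C@@]2(O[Si](CC)(CC)CC)C(C)C)[C@H](O[Si](CC)(CC)CC)[C@@H]1OC(=O)CCl
A1 | alternative 1 | tert-butyldimethylsilyl ether of the 8-hydroxydauca-5,9-dien-4-one ethylene ketal (spiro-dioxolane at C4) | CC(C)(C)[Si](C)(C)O[C@@H]1CC=C2[C@](C)(CCC23OCCO3)C=C1
A2 | alternative 2 | ethyl 2-[2-(tert-butyldimethylsilyloxy)ethyl]-2-methyl-5-oxocyclopentane-1-carboxylate | CCOC(=O)C1C(=O)CC[C@]1(C)CCO[Si](C)(C)C(C)(C)C
A3 | alternative 3 | cis-fused 2,2-dimethyl-1-oxa-2-silabicyclo[3.3.0]octane with the isopropyl group on the ring-fusion carbinol carbon and methyl and allyl groups on the adjacent quaternary carbon | C=CC[C@@]1(C)CC[C@]2(C(C)C)O[Si](C)(C)C[C@H]12
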